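Before any ratio can be reckoned for this flask, we must decide where G comes from, and two chemists decide differently.

| flask | J | E | remark | time |
|---|---|---|---|---|
| ochre | 0.20 mM | 10 µM | the very flask that is asked about, followed so far |  |
| blue | 0.10 mM | 10 µM | run made earlier |  |
| flask | 0.20 mM | 10 µM |  | 3.0 min |

| run | time / s | G / % | D / % |
|---|---|---|---|
| ochre | 10.0 | 0.5 | 22.4 |
| ochre | 15.0 | 1.9 | 28.8 |
| ochre | 40.0 | 7.5 | 37.1 |
| blue | 15.0 | 2.0 | 28.2 |
| blue | 40.0 | 7.7 | 37.4 |
| blue | 80.0 | 17.2 | 35.6 |
| blue | 120 | 24.7 | 32.2 |

(each reading ± 0.3 percentage points)

1. ratio of G to D at 0.40 s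
2. ratio of G to D at 8.0 s
3. ratio of G to D at 3.0 min

- the earlier runs were read with a standard deviation of 0.3 percentage points

The first chemist holds that J gives D and G side by side, so that G to D keeps one value from the start. He reads that value from the earliest ochre reading, 0.0223 at 10.0 s. The second chemist, with whom I reckon, holds that G is made from D, and treats G as a small correction to D.

Between 15.0 s and 40.0 s of the ochre run, the G gained, divided by the mean D and by the time elapsed, gives 0.00680 s⁻¹. Call this reading the handover constant, the net share of the D present that becomes G each second.

While D rises in proportion to time, G rises with the square of time, and D's own rate cancels. So G to D is half the handover constant times the time. That gives 0.00136 at 0.40 s and 0.0272 at 8.0 s. I expect the second to lie low, because ochre D gains less per second between 10.0 s and 15.0 s than before.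

She points to the ratio of 0.202 at 40.0 s. He answers that his reading carries a scatter of 0.3 points and that no reading lies near 0.40 s.

Late on, G is no correction. Blue, whose percentages match ochre at 40.0 s, reads 0.767 at 120 s, with D moving from 35.6% to 32.2% over its last interval. With D taken as flat, the ratio climbs by the full constant per second, and I commit to 1.17 at 3.0 min.

The forecast, a shade apart from my numbers, stands on her side, “because G is second-generation”, with 0.0013, 0.026 and 1.24.

The asked flask gives 0.00144, 0.0315 and 1.18, so at 0.40 s the ratio lies far below his value.

    J ⇌ D (K = 0.829, k = 0.0328 s⁻¹)
    D + E ⇌ G + E, rate k2*[E]*[D] forward; the back reaction follows from the equilibrium constant (K = 3.10, k = 716 M⁻¹ s⁻¹)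

A ratio that keeps one value finds its region late, though far above the value he read: at 30.0 min this flask's G to D stands at 3.10, beside the second step's equilibrium constant of 3.1. The step's rate carries E, so the handover constant is a pseudo-first-order constant that scales with E. In the neighbour with 0.0025 mM of E, a quarter of the charge, it predicts 3.40 × 10⁻⁴ at 0.40 s, and that flask gives 3.60 × 10⁻⁴.

(Readings and results stem from a simulated flask for an exercise.)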